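**Retrosynthetic overview**
- Target 17 is a 1-aryltetralin in which C2 and C3 of ring B carry two cis CH2OH arms, both trans to the C1 aryl (1R,2S,3R); ring A (7-OH, 6-OMe) and the pendant guaiacyl ring are aromatic spectators.
- Both arms come from cis-diester 15, made by syn bis-methoxycarbonylation of the C2=C3 alkene of (1R)-1-aryl-1,4-dihydronaphthalene 14 on the face away from the C1 aryl (two C–C bonds, two stereocentres).
- Ring B, the only ring formed, is closed by ring-closing metathesis of diene 13; C1 is set before that by copper-catalysed enantioselective SN2′ arylation of ring A cinnamyl bromide 9 with aryl Grignard 12.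
- Bromide 9 comes from isovanillin (O-benzylation, bromination para to OBn, Horner–Wadsworth–Emmons, Suzuki allylation, DIBAL-H, PBr3); 12 comes from 4-bromo-2-methoxyphenol.
- End game: LiAlH4 reduction of both esters, then hydrogenolysis of both benzyl ethers.

Key step: step 10

Remark on the chemistry: the antipode of the chiral carbene ligand in step 8 is taken to be the one that gives (R)-13; the sense of induction on this ortho-substituted substrate is to be confirmed on the first run, and the mirror-image ligand would be used otherwise.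

**Route**

Step 1
Reactants: 1 isovanillin (3-hydroxy-4-methoxybenzaldehyde)
Product: 2 3-(benzyloxy)-4-methoxybenzaldehyde
Conditions: BnBr, K2CO3, DMF, rt
Reagents that add atoms: benzyl bromide, BrCc1ccccc1
Why: Williamson etherification of the phenoxide with a benzylic halide; the aldehyde is inert to carbonate base.

Step 2
Reactants: 2 3-(benzyloxy)-4-methoxybenzaldehyde
Product: 3 5-(benzyloxy)-2-bromo-4-methoxybenzaldehyde
Conditions: Br2 (1.1 equiv), NaOAc, AcOH, rt
Reagents that add atoms: bromine, BrBr
Why: Electrophilic aromatic bromination should go para to the benzyloxy group (the site ortho to it is flanked by the formyl group), which is the carbon that becomes C4a.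

Step 3
Reactants: 3 5-(benzyloxy)-2-bromo-4-methoxybenzaldehyde; 4 triethyl phosphonoacetate
Product: 5 ethyl (E)-3-[5-(benzyloxy)-2-bromo-4-methoxyphenyl]prop-2-enoate
Conditions: NaH, THF, 0 °C to rt
Reagents that add atoms: none
Why: Horner–Wadsworth–Emmons olefination with a stabilised phosphonate gives the (E)-enoate, and placing it before the allylation removes the aldehyde that allylboronate 6 would otherwise attack.

Step 4
Reactants: 5 ethyl (E)-3-[5-(benzyloxy)-2-bromo-4-methoxyphenyl]prop-2-enoate; 6 allylboronic acid pinacol ester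
Product: 7 ethyl (E)-3-[2-allyl-5-(benzyloxy)-4-methoxyphenyl]prop-2-enoate
Conditions: Pd(PPh3)4 (5 mol %), CsF (3 equiv), THF, reflux, degassed
Reagents that add atoms: none
Why: Suzuki–Miyaura coupling of the aryl bromide with the fluoride-activated allylboronate installs the allyl arm (future C3 and C4) without touching the enoate.

Step 5
Reactants: 7 ethyl (E)-3-[2-allyl-5-(benzyloxy)-4-methoxyphenyl]prop-2-enoate
Product: 8 (E)-3-[2-allyl-5-(benzyloxy)-4-methoxyphenyl]prop-2-en-1-ol
Conditions: i-Bu2AlH (2.5 equiv), CH2Cl2, −78 to 0 °C; aqueous potassium sodium tartrate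
Reagents that add atoms: none
Why: DIBAL-H reduces the conjugated ester by 1,2-addition to the (E)-allylic alcohol at low temperature, leaving both alkenes and the benzyl ether intact.

Step 6
Reactants: 8 (E)-3-[2-allyl-5-(benzyloxy)-4-methoxyphenyl]prop-2-en-1-ol
Product: 9 1-allyl-4-(benzyloxy)-2-[(E)-3-bromoprop-1-enyl]-5-methoxybenzene
Conditions: PBr3 (0.4 equiv), Et2O, 0 °C; aqueous NaHCO3 wash, used crude at once
Reagents that add atoms: phosphorus tribromide, BrP(Br)Br
Why: PBr3 converts the primary allylic alcohol into the bromide with the conjugated linear (E)-isomer favoured; the electron-rich bromide is taken on without chromatography to avoid ionisation on silica.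

Step 7
Reactants: 10 4-bromo-2-methoxyphenol
Product: 11 1-(benzyloxy)-4-bromo-2-methoxybenzene
Conditions: BnBr, K2CO3, DMF, rt
Reagents that add atoms: benzyl bromide, BrCc1ccccc1
Why: Williamson etherification; the benzyl ether masks the phenol for the Grignard step.

Step 8
Reactants: 11 1-(benzyloxy)-4-bromo-2-methoxybenzene; 9 1-allyl-4-(benzyloxy)-2-[(E)-3-bromoprop-1-enyl]-5-methoxybenzene
Product: 13 1-(benzyloxy)-4-{(1R)-1-[2-allyl-5-(benzyloxy)-4-methoxyphenyl]prop-2-en-1-yl}-2-methoxybenzene, via arylmagnesium bromide 12 (not isolated)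
Conditions: Mg, Et2O, reflux (I2 initiation); then slow addition to 9, CuBr·SMe2 (5 mol %), C2-symmetric chiral 1,3-bis(arylmethyl)-4,5-diphenylimidazolinium tetrafluoroborate (carbene precursor, 6 mol %), CH2Cl2, −78 °C
Reagents that add atoms: none
Why: Grignard formation followed by copper-catalysed enantioselective allylic substitution (SN2′), a reaction type established for aryl Grignard reagents and cinnamyl bromides with chiral carbene–copper catalysts; the aryl–copper species should attack the benzylic γ-carbon and the ligand selects the alkene face, setting C1 as (R).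

Step 9
Reactants: 13 1-(benzyloxy)-4-{(1R)-1-[2-allyl-5-(benzyloxy)-4-methoxyphenyl]prop-2-en-1-yl}-2-methoxybenzene
Product: 14 (1R)-7-(benzyloxy)-1-[4-(benzyloxy)-3-methoxyphenyl]-6-methoxy-1,4-dihydronaphthalene
Conditions: second-generation Grubbs catalyst, (H2IMes)(PCy3)Cl2Ru=CHPh (3 mol %), 1,4-benzoquinone (10 mol %), CH2Cl2 (0.01 M), 40 °C; stored cold under argon
Reagents that add atoms: none
Why: Ring-closing metathesis of the two terminal alkenes should close the six-membered ring B with loss of ethene, benzoquinone intercepting ruthenium hydrides so that C2=C3 does not migrate and C1 is untouched.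

Step 10
Reactants: 14 (1R)-7-(benzyloxy)-1-[4-(benzyloxy)-3-methoxyphenyl]-6-methoxy-1,4-dihydronaphthalene
Product: 15 dimethyl (1R,2S,3R)-7-(benzyloxy)-1-[4-(benzyloxy)-3-methoxyphenyl]-6-methoxy-1,2,3,4-tetrahydronaphthalene-2,3-dicarboxylate
Conditions: Pd(TFA)2 (5 mol %), N,N′-bis(2,6-dimethylphenyl)butane-2,3-diimine (5.5 mol %), p-TsOH·H2O (5 mol %), 1,4-benzoquinone (1.5 equiv), CO (4 bar), MeOH/THF 7:1, 20 °C
Reagents that add atoms: carbon monoxide, [C-]#[O+]; methanol, CO
Why: This is the known palladium-catalysed oxidative bis-alkoxycarbonylation of 1,2-disubstituted and cyclic alkenes to syn-succinates, applied here to a new substrate: diimine-ligated divalent palladium forms a Pd–CO2Me species from CO and methanol, the alkene inserts into it in a syn fashion, CO inserts into the resulting alkyl–palladium bond with retention, and methanolysis of the acyl–palladium releases the diester and zerovalent palladium, which benzoquinone and acid return to the divalent state. No ring is closed; both new C–C bonds (at C2 and C3) form on the palladium-bearing face, so the two esters are necessarily cis. The face is chosen by the C1 aryl, which sits pseudoaxial on the flattened boat of ring B to avoid the peri C8–H and shields its own side of C2=C3, so the catalyst approaches anti to it and C2 (S) and C3 (R) are set under substrate control with a 1,2-trans relationship. Regiochemistry is immaterial because both alkene carbons receive the same group. The step needs CO insertion to outrun β-hydride elimination toward C1 or C4 and any migration of the alkene into conjugation (which would erase C1); CO pressure, the rigid chelating diimine, ambient temperature and the quinone, which removes palladium hydride, are what should secure this.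

Step 11
Reactants: 15 dimethyl (1R,2S,3R)-7-(benzyloxy)-1-[4-(benzyloxy)-3-methoxyphenyl]-6-methoxy-1,2,3,4-tetrahydronaphthalene-2,3-dicarboxylate
Product: 16 [(1R,2S,3R)-7-(benzyloxy)-1-[4-(benzyloxy)-3-methoxyphenyl]-6-methoxy-1,2,3,4-tetrahydronaphthalene-2,3-diyl]dimethanol
Conditions: LiAlH4 (3 equiv), THF, 0 °C; Fieser work-up
Reagents that add atoms: none
Why: LiAlH4 reduces both esters to primary alcohols and at 0 °C should do so faster than it enolises them, so the cis C2/C3 configuration is kept.

Step 12
Reactants: 16 [(1R,2S,3R)-7-(benzyloxy)-1-[4-(benzyloxy)-3-methoxyphenyl]-6-methoxy-1,2,3,4-tetrahydronaphthalene-2,3-diyl]dimethanol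
Product: 17 (1R,2S,3R)-1-(4-hydroxy-3-methoxyphenyl)-2,3-bis(hydroxymethyl)-6-methoxy-1,2,3,4-tetrahydronaphthalen-7-ol (target)
Conditions: H2 (1 atm), 10% Pd/C, EtOAc/MeOH, rt
Reagents that add atoms: none
Why: Catalytic hydrogenolysis cleaves the two benzyl aryl ethers, and no other group in 16 is reducible under these conditions.

**Compound list**
1 | isovanillin (3-hydroxy-4-methoxybenzaldehyde) | COc1ccc(C=O)cc1O | starting material
2 | 3-(benzyloxy)-4-methoxybenzaldehyde | COc1ccc(C=O)cc1OCc1ccccc1 | intermediate
3 | 5-(benzyloxy)-2-bromo-4-methoxybenzaldehyde | COc1cc(Br)c(C=O)cc1OCc1ccccc1 | intermediate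
4 | triethyl phosphonoacetate | CCOC(=O)CP(=O)(OCC)OCC | starting material
5 | ethyl (E)-3-[5-(benzyloxy)-2-bromo-4-methoxyphenyl]prop-2-enoate | CCOC(=O)/C=C/c1cc(OCc2ccccc2)c(OC)cc1Br | intermediate
6 | allylboronic acid pinacol ester | C=CCB1OC(C)(C)C(C)(C)O1 | starting material
7 | ethyl (E)-3-[2-allyl-5-(benzyloxy)-4-methoxyphenyl]prop-2-enoate | CCOC(=O)/C=C/c1cc(OCc2ccccc2)c(OC)cc1CC=C | intermediate
8 | (E)-3-[2-allyl-5-(benzyloxy)-4-methoxyphenyl]prop-2-en-1-ol | OC/C=C/c1cc(OCc2ccccc2)c(OC)cc1CC=C | intermediate
9 | 1-allyl-4-(benzyloxy)-2-[(E)-3-bromoprop-1-enyl]-5-methoxybenzene | BrC/C=C/c1cc(OCc2ccccc2)c(OC)cc1CC=C | intermediate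
10 | 4-bromo-2-methoxyphenol | COc1cc(Br)ccc1O | starting material
11 | 1-(benzyloxy)-4-bromo-2-methoxybenzene | COc1cc(Br)ccc1OCc1ccccc1 | intermediate
12 | [4-(benzyloxy)-3-methoxyphenyl]magnesium bromide (ethereal solution, not isolated) | COc1cc([Mg]Br)ccc1OCc1ccccc1 | intermediate
13 | 1-(benzyloxy)-4-{(1R)-1-[2-allyl-5-(benzyloxy)-4-methoxyphenyl]prop-2-en-1-yl}-2-methoxybenzene | COc1cc([C@@H](C=C)c2cc(OCc3ccccc3)c(OC)cc2CC=C)ccc1OCc1ccccc1 | intermediate
14 | (1R)-7-(benzyloxy)-1-[4-(benzyloxy)-3-methoxyphenyl]-6-methoxy-1,4-dihydronaphthalene | COc1cc([C@@H]2c3cc(OCc4ccccc4)c(OC)cc3CC=C2)ccc1OCc1ccccc1 | intermediate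
15 | dimethyl (1R,2S,3R)-7-(benzyloxy)-1-[4-(benzyloxy)-3-methoxyphenyl]-6-methoxy-1,2,3,4-tetrahydronaphthalene-2,3-dicarboxylate (1,2-trans, 2,3-cis) | COc1cc([C@@H]2c3cc(OCc4ccccc4)c(OC)cc3C[C@@H](C(=O)OC)[C@H]2C(=O)OC)ccc1OCc1ccccc1 | intermediate
16 | [(1R,2S,3R)-7-(benzyloxy)-1-[4-(benzyloxy)-3-methoxyphenyl]-6-methoxy-1,2,3,4-tetrahydronaphthalene-2,3-diyl]dimethanol | COc1cc([C@@H]2c3cc(OCc4ccccc4)c(OC)cc3C[C@@H](CO)[C@H]2CO)ccc1OCc1ccccc1 | intermediate
17 | (1R,2S,3R)-1-(4-hydroxy-3-methoxyphenyl)-2,3-bis(hydroxymethyl)-6-methoxy-1,2,3,4-tetrahydronaphthalen-7-ol | COc1cc([C@@H]2c3cc(O)c(OC)cc3C[C@@H](CO)[C@H]2CO)ccc1O | target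

**Totals**
Total step count: 12. Longest linear sequence: 11 steps (steps 1–6 and 8–12, from isovanillin).

**Steps most likely to fail**

Step 10 (key step). After the first insertion the alkyl–palladium intermediate may undergo β-hydride elimination toward C1 or C4 instead of CO insertion, or palladium hydride may move C2=C3 into conjugation with loss of the C1 stereocentre. Allylic C–H palladation and incomplete facial discrimination are further ways for the step to underperform. The fallback sets out from 14 and returns at 16, installing the two carbons by a thermal cycloaddition and then cutting the bond between them. Dichloroketene (from trichloroacetyl chloride and Zn–Cu couple, Et2O) would add in a [2+2] fashion to C2=C3 from the face away from the C1 aryl to give the cis-fused dichlorocyclobutanone F1 (drawn with the carbonyl on C2; the other regioisomer would converge on the same diol). Zn in AcOH would remove both chlorines to give the cyclobutanone F2. LDA/TMSCl at −78 °C would enolise on the methylene side to the silyl enol ether F3. Ozonolysis with one equivalent of O3 (CH2Cl2/MeOH, −78 °C; the enol ether reacts far faster than the alkoxyarenes) and NaBH4 work-up would give the hydroxy acid F4, which on acidification closes to the cis-fused γ-lactone F5. LiAlH4 in THF would reduce F5 to diol 16.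

Step 8. Direct (α) substitution may compete and give the linear 1,3-diarylpropene, enantiofacial discrimination may be eroded by the ortho-allyl group, and the electron-rich allylic bromide may ionise before it couples. The fallback sets out from alcohol 8 and Grignard solution 12 and returns at 13, replacing the copper SN2′ reaction by iridium-catalysed branched-selective allylic arylation. Alcohol 8 would be converted with methyl chloroformate and pyridine into the stable methyl carbonate F6. Grignard 12 would be transmetalated with ZnBr2 to the arylzinc bromide F7. [Ir(cod)Cl]2 with a chiral binaphthol-derived phosphoramidite bearing a bis(1-phenylethyl)amine unit (antipode chosen for R), LiBr, THF, rt, would join F6 and F7 through an allyliridium intermediate attacked at its aryl-substituted terminus, giving diene 13.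

Step 4. Palladium hydride formed during the coupling may move the allyl double bond into conjugation with ring A (the propenyl arene would give an indene on metathesis), and the allylboronate may be lost by protodeboronation before transmetalation. The fallback sets out from 3 and returns at 7, introducing the allyl group by organometallic alkylation instead of cross-coupling. Aldehyde 3 would be protected with HC(OMe)3 and p-TsOH in MeOH as the dimethyl acetal F8. Bromine–lithium exchange (n-BuLi, THF, −78 °C), transmetalation with CuBr·SMe2 and alkylation with allyl bromide would give the allyl acetal F9. Aqueous HCl in THF would release 2-allyl-5-(benzyloxy)-4-methoxybenzaldehyde F10, and Horner–Wadsworth–Emmons olefination of F10 with 4 (NaH, THF) would give 7.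

**Further compounds**
F1 | step 10 | cis-fused 2,2-dichlorocyclobutanone across C2–C3 of the (1R)-1-aryltetralin (carbonyl carbon on C2, CCl2 on C3, four-membered ring anti to the C1 aryl) | COc1cc([C@@H]2c3cc(OCc4ccccc4)c(OC)cc3C[C@@H]3[C@H]2C(=O)C3(Cl)Cl)ccc1OCc1ccccc1
F2 | step 10 | cis-fused cyclobutanone across C2–C3 (carbonyl carbon on C2, CH2 on C3) | COc1cc([C@@H]2c3cc(OCc4ccccc4)c(OC)cc3C[C@@H]3[C@H]2C(=O)C3)ccc1OCc1ccccc1
F3 | step 10 | trimethylsilyl enol ether of F2 (cyclobutene C(OSiMe3)=CH, silyloxy carbon on C2) | COc1cc([C@@H]2c3cc(OCc4ccccc4)c(OC)cc3C[C@@H]3[C@H]2C(O[Si](C)(C)C)=C3)ccc1OCc1ccccc1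
F4 | step 10 | hydroxy acid: C2 carboxylic acid and C3 hydroxymethyl, cis to each other and trans to the C1 aryl | COc1cc([C@@H]2c3cc(OCc4ccccc4)c(OC)cc3C[C@@H](CO)[C@H]2C(=O)O)ccc1OCc1ccccc1
F5 | step 10 | cis-fused γ-lactone (C2–C(=O)–O–CH2–C3) | COc1cc([C@@H]2c3cc(OCc4ccccc4)c(OC)cc3C[C@@H]3[C@H]2C(=O)OC3)ccc1OCc1ccccc1
F6 | step 8 | (E)-3-[2-allyl-5-(benzyloxy)-4-methoxyphenyl]prop-2-enyl methyl carbonate | COC(=O)OC/C=C/c1cc(OCc2ccccc2)c(OC)cc1CC=C
F7 | step 8 | [4-(benzyloxy)-3-methoxyphenyl]zinc bromide | COc1cc([Zn]Br)ccc1OCc1ccccc1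
F8 | step 4 | 1-(benzyloxy)-4-bromo-5-(dimethoxymethyl)-2-methoxybenzene | COc1cc(Br)c(C(OC)OC)cc1OCc1ccccc1
F9 | step 4 | 1-allyl-4-(benzyloxy)-2-(dimethoxymethyl)-5-methoxybenzene | COc1cc(CC=C)c(C(OC)OC)cc1OCc1ccccc1
F10 | step 4 | 2-allyl-5-(benzyloxy)-4-methoxybenzaldehyde | COc1cc(CC=C)c(C=O)cc1OCc1ccccc1
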